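The constants used here are assumed.

The second intermediate is the reagent I have to catch: it comes from the partner, and each one either couples with the open intermediate to give target or falls apart to decomposed reagent.

in all of them: time 2.0 h

| flask | substrate | partner | remark |
|---|---|---|---|
| Thursday's | 0.020 M | 0.0180 M | everything together at the start |
| Wednesday's | 0.020 M | 0.0180 M (fed, over 80 min) | all else is in the flask from the start; the feed brings no volume worth counting |
| Sunday's | 0.020 M (fed, over 80 min) | 0.0180 M | all else is in the flask from the start; the feed brings no volume worth counting |

    substrate → open intermediate (k1 = 0.00117 s⁻¹)
    partner → second intermediate (k2 = 0.00149 s⁻¹)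
    open intermediate + second intermediate → target (k3 = 0.0768 M⁻¹ s⁻¹)
    2 open intermediate → homo product (k4 = 0.0307 M⁻¹ s⁻¹)
    target ⇌ isomer of the product (K5 = 0.64, k5 = 2.93 × 10⁻⁴ s⁻¹)
    second intermediate → decomposed reagent (k6 = 4.83 × 10⁻⁴ s⁻¹)

- percent here means substrate units held: one homo product counts as two
- a doubled species enters its step squared and goes two at a time
- run time (Thursday's): 2.0 h

- the flask that comes out highest in amount of target, in percent of the substrate charged, or "all alike" when all lie within 1.5 percentage points (Thursday's / Wednesday's / Sunday's / all alike)
- target at the end, in percent of the substrate charged, Thursday's
- target at the end, in percent of the substrate charged, Wednesday's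
- target at the end, in percent of the substrate charged, Sunday's

Let x be the open intermediate as a fraction of the substrate charge. A second intermediate then faces two first-order chances, coupling at 0.0768 M⁻¹ s⁻¹ times the substrate charge times x, and decomposing at 4.83 × 10⁻⁴ s⁻¹. The two run level at 31.4 %, a fraction I call the catch point, and the share caught is x/(x + catch point). By charge the partner is the limiting reagent, 0.0180 M against 0.020 M, so I take the coupled fraction as the charge ratio 0.900 times that share.

What x does a second intermediate meet? Its life by decomposition is 34.5 min, and substrate's half-life of 9.87 min is shorter, so in Thursday's and Wednesday's I take the open intermediate as formed at the start. I let it fall by dimerising as 1/(1 + g × time), with g = 0.0737 min⁻¹. The target-isomer relaxation half-life of 0.256 h is shorter than the run, so I let target keep the equilibrium share, 61.0 % of what coupled.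

Thursday's, time = one life: x = 28.2 %, coupled 42.6 %, target 26.0 %.

Wednesday's, time = middle of the feed plus one life, 74.5 min: x = 15.4 %, target 18.0 %.

Sunday's, x climbs from zero over one life, after substrate's lag of 14.2 min, and I take the mean: x = 12.7 %, target 15.8 %.

So I put Thursday's highest, the one flask of these where my x stands nearest the catch point.

The forecast also says Thursday's, with 27 % for Thursday's, 19 % for Wednesday's and 17 % for Sunday's, holding that “adding them together gives the best overlap of the two intermediates”. Its figures stand above mine by 1 percentage point for Thursday's, 1.00 point for Wednesday's and 1.2 points for Sunday's.

The flasks give 27.0 % for Thursday's, 19.2 % for Wednesday's and 16.6 % for Sunday's, so Thursday's comes out highest, as the forecast said.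

Thursday's recipe with the partner cut to 0.0045 M, a quarter of its charge, keeps the substrate charge and so the catch point of 31.4 %. Holding x at 28.2 %, I reckon coupled material at 10.6 % of the substrate charge and target at 6.49 %. That flask ends with homo product at 75.5 % and target at 7.59 %.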